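**Plan**

1. Retrosynthesis: remove the four O‑benzyl groups, then the epoxide oxygen (back to a prenyl alkene), then the C3–H bond (back to a C3=C4 silyl enol ether). Ring C is then cut at C2–C3 and C4–C4a into a ring A aryloxymethyl acetate and a ring B silyl ynol ether, which goes back to an aryl alkyne, an aldehyde and an aryl bromide.
2. Forward: ring A fragment 2 (one step) and ring B fragment 9 (four steps) are joined in step 6, where ring C arises by a cationic [4+2] annulation. C3 is then protonated, the prenyl alkene epoxidised and the benzyl ethers removed.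
3. Enabling feature: ring A is a phloroglucinol ring, so C4a lies ortho or para to O1 and to the oxygens on C5 and C7. The O1–C2 unit can therefore be ionised to an aryloxymethyl cation (a 2‑oxadiene) whose ortho carbon closes onto C4, while the ynol ether supplies C3 and C4 at the ketone oxidation level.
4. Stereochemistry: C3 (S) comes from catalyst‑controlled protonation of the silyl enol ether delivered by the key step. The epoxide carbon (R) comes from reagent control in a Shi epoxidation with the D‑fructose‑derived ketone. Later steps are neutral or near neutral to keep both.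

Key step: step 6

Assumption: 3,5‑bis(benzyloxy)phenol and 3‑bromo‑4,5‑dihydroxybenzaldehyde are taken as purchasable; the latter is otherwise one demethylation away from 5‑bromovanillin.
Assumption: the enantiomer of the binaphthyl‑derived acid in step 7 is chosen by trial to deliver the proton to the face of C3 that gives the (3S) ketone.

**Step 1**
Reactants: 1 3,5‑bis(benzyloxy)phenol
Product: 2 [3,5‑bis(benzyloxy)phenoxy]methyl acetate
Conditions: BrCH2OAc, i‑Pr2NEt, DMF, 0 °C → rt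
Reagents that add atoms: bromomethyl acetate CC(=O)OCBr
Why: Williamson‑type O‑alkylation of the phenol with bromomethyl acetate under an amine base, the standard way to aryl acetoxymethyl ethers, which avoids acyl transfer from the product to phenoxide.

**Step 2**
Reactants: 3 3‑bromo‑4,5‑dihydroxybenzaldehyde
Product: 4 3,4‑bis(benzyloxy)‑5‑bromobenzaldehyde
Conditions: BnBr, K2CO3, DMF, 60 °C
Reagents that add atoms: benzyl bromide BrCc1ccccc1
Why: Williamson etherification of both catechol hydroxyls, giving a protecting group that survives every later step and leaves by neutral hydrogenolysis.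

**Step 3**
Reactants: 4 3,4‑bis(benzyloxy)‑5‑bromobenzaldehyde
Product: 5 3,4‑bis(benzyloxy)‑5‑(3‑methylbut‑2‑en‑1‑yl)benzaldehyde
Conditions: Bu3SnCH2CH=CMe2, Pd(PPh3)4 (5 mol %), LiCl, DMF, 100 °C
Reagents that add atoms: tributyl(3‑methylbut‑2‑en‑1‑yl)stannane CCCC[Sn](CCCC)(CCCC)CC=C(C)C
Why: Stille coupling of an aryl bromide with a prenylstannane on zerovalent palladium, in which reductive elimination at the less hindered allyl terminus should give the linear prenyl arene and the aldehyde is tolerated.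

**Step 4**
Reactants: 5 3,4‑bis(benzyloxy)‑5‑(3‑methylbut‑2‑en‑1‑yl)benzaldehyde
Product: 6 1,2‑bis(benzyloxy)‑5‑ethynyl‑3‑(3‑methylbut‑2‑en‑1‑yl)benzene
Conditions: dimethyl (1‑diazo‑2‑oxopropyl)phosphonate, K2CO3, MeOH/THF, rt
Reagents that add atoms: dimethyl (1‑diazo‑2‑oxopropyl)phosphonate COP(=O)(OC)C(=[N+]=[N-])C(C)=O
Why: Ohira–Bestmann variant of the Seyferth–Gilbert homologation, which converts an aryl aldehyde into the terminal alkyne under mild carbonate conditions that leave the benzyl ethers and the prenyl group untouched.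

**Step 5**
Reactants: 6 1,2‑bis(benzyloxy)‑5‑ethynyl‑3‑(3‑methylbut‑2‑en‑1‑yl)benzene
Product: 9 ({[3,4‑bis(benzyloxy)‑5‑(3‑methylbut‑2‑en‑1‑yl)phenyl]ethynyl}oxy)tri(propan‑2‑yl)silane, via lithium acetylide 7 (not isolated), via lithium ynolate 8 (not isolated)
Conditions: LiN(SiMe3)2, THF, −78 °C; t‑BuOOLi (from t‑BuOOH and LiN(SiMe3)2), −78 → 0 °C; i‑Pr3SiOTf, −78 → 0 °C
Reagents that add atoms: tert‑butyl hydroperoxide CC(C)(C)OO; triisopropylsilyl trifluoromethanesulfonate CC(C)[Si](OS(=O)(=O)C(F)(F)F)(C(C)C)C(C)C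
Why: Oxidation of a lithium acetylide by lithium tert‑butyl peroxide to the ynolate followed by O‑silylation with a bulky silyl triflate, the established route from terminal alkynes to stable triisopropylsilyl ynol ethers.

**Step 6**
Reactants: 2 [3,5‑bis(benzyloxy)phenoxy]methyl acetate; 9 ({[3,4‑bis(benzyloxy)‑5‑(3‑methylbut‑2‑en‑1‑yl)phenyl]ethynyl}oxy)tri(propan‑2‑yl)silane
Product: 12 5,7‑bis(benzyloxy)‑3‑[3,4‑bis(benzyloxy)‑5‑(3‑methylbut‑2‑en‑1‑yl)phenyl]‑4‑[(triisopropylsilyl)oxy]‑2H‑chromene, via aryloxymethyl oxocarbenium triflate 10 (not isolated), via O‑silyl ketenium triflate 11 (not isolated)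
Conditions: 2 (1.0 equiv), 9 (1.2 equiv), 2,6‑di‑tert‑butyl‑4‑methylpyridine (1.5 equiv), 4 Å molecular sieves, CH2Cl2, −78 °C; Me3SiOTf (1.1 equiv) added last, −78 → −20 °C
Reagents that add atoms: none
Why: Proposed new method: Me3SiOTf ionises the acetoxymethyl ether of 2 to the aryloxymethyl cation 10, a cationic 2‑oxadiene, and the oxygen‑polarised alkyne of 9 attacks its CH2 carbon through the aryl‑bearing carbon (C2–C3 bond) to give the O‑silyl ketenium ion 11, whose central carbon is captured by the ortho carbon of ring A (C4–C4a bond) before the pyridine base removes the ring proton, so the event is a stepwise cationic [4+2] annulation. The closest known reaction types are the oxa‑Povarov reaction of aryl oxocarbenium ions with alkenes and the acid‑promoted arene cyclisation of siloxyalkynes through silyl ketenium ions, which is the second half of this event. Ring C closes as a six‑membered ring by 6‑exo‑dig Friedel–Crafts attack on the sp carbon of the ketenium ion, the C=O bond staying outside the ring, and the product is a neutral silyl enol ether that does not ionise again. No stereocentre is formed, because C3 leaves the step as an sp2 carbon ready for step 7. The step needs the cation to choose the ynol ether over the prenyl alkene and over the electron‑rich arenes, which the much higher π‑nucleophilicity of the silyl ynol ether should secure when the silyl triflate is added last at −78 °C to a mixture holding 9 in slight excess, and the hindered base keeps free acid from protonating 9. The site of ring closure is unambiguous because the two ortho carbons of the 3,5‑dioxygenated phenoxy ring are equivalent and each lies ortho or para to all three ring oxygens.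

**Step 7**
Reactants: 12 5,7‑bis(benzyloxy)‑3‑[3,4‑bis(benzyloxy)‑5‑(3‑methylbut‑2‑en‑1‑yl)phenyl]‑4‑[(triisopropylsilyl)oxy]‑2H‑chromene
Product: 13 (3S)‑5,7‑bis(benzyloxy)‑3‑[3,4‑bis(benzyloxy)‑5‑(3‑methylbut‑2‑en‑1‑yl)phenyl]‑2,3‑dihydro‑4H‑chromen‑4‑one
Conditions: 3,3'‑bis(2,4,6‑triisopropylphenyl)‑1,1'‑binaphthyl‑2,2'‑diyl N‑triflylthiophosphoramide (5–10 mol %, the antipode that gives 3S), PhOH (1.1 equiv), toluene, −20 °C → rt
Reagents that add atoms: none
Why: Catalytic enantioselective protonation of a silyl enol ether of an α‑aryl cyclic ketone by a chiral Brønsted acid, in which the proton is delivered to one face of C3 inside the chiral ion pair while phenol takes over the silyl group, setting (3S) under acidic, non‑enolising conditions.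

**Step 8**
Reactants: 13 (3S)‑5,7‑bis(benzyloxy)‑3‑[3,4‑bis(benzyloxy)‑5‑(3‑methylbut‑2‑en‑1‑yl)phenyl]‑2,3‑dihydro‑4H‑chromen‑4‑one
Product: 14 (3S)‑5,7‑bis(benzyloxy)‑3‑[3,4‑bis(benzyloxy)‑5‑{[(2R)‑3,3‑dimethyloxiran‑2‑yl]methyl}phenyl]‑2,3‑dihydro‑4H‑chromen‑4‑one
Conditions: D‑fructose‑derived Shi ketone (1,2:4,5‑di‑O‑isopropylidene‑β‑D‑erythro‑2,3‑hexodiulo‑2,6‑pyranose, 1–3 equiv), KHSO5 (as Oxone), NaHCO3, aq Na2H2EDTA, MeCN/CH2(OMe)2, 0 °C, pH 7–8
Reagents that add atoms: potassium peroxymonosulfate [K+].[O-]S(=O)(=O)OO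
Why: Shi epoxidation, in which the dioxirane of the D‑fructose‑derived ketone transfers oxygen to the only trisubstituted alkene through a spiro transition state and should give the (R) epoxide by reagent control, while the pH 7–8 buffer keeps the C3–H of the α‑aryl ketone from exchanging.

**Step 9**
Reactants: 14 (3S)‑5,7‑bis(benzyloxy)‑3‑[3,4‑bis(benzyloxy)‑5‑{[(2R)‑3,3‑dimethyloxiran‑2‑yl]methyl}phenyl]‑2,3‑dihydro‑4H‑chromen‑4‑one
Product: 15 (3S)‑3‑[3,4‑dihydroxy‑5‑{[(2R)‑3,3‑dimethyloxiran‑2‑yl]methyl}phenyl]‑5,7‑dihydroxy‑2,3‑dihydro‑4H‑chromen‑4‑one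
Conditions: H2 (1 atm), Pd/C (acid‑free), EtOAc, rt; filtration, concentration below rt
Reagents that add atoms: none
Why: Hydrogenolysis of aryl benzyl ethers over Pd/C under neutral conditions, which should touch neither the non‑benzylic trialkyl epoxide nor the enolisable C3 centre.

**Compound list**

1 | 3,5‑bis(benzyloxy)phenol | Oc1cc(OCc2ccccc2)cc(OCc2ccccc2)c1 | starting material
2 | [3,5‑bis(benzyloxy)phenoxy]methyl acetate | CC(=O)OCOc1cc(OCc2ccccc2)cc(OCc2ccccc2)c1 | intermediate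
3 | 3‑bromo‑4,5‑dihydroxybenzaldehyde | O=Cc1cc(O)c(O)c(Br)c1 | starting material
4 | 3,4‑bis(benzyloxy)‑5‑bromobenzaldehyde | O=Cc1cc(OCc2ccccc2)c(OCc2ccccc2)c(Br)c1 | intermediate
5 | 3,4‑bis(benzyloxy)‑5‑(3‑methylbut‑2‑en‑1‑yl)benzaldehyde | O=Cc1cc(OCc2ccccc2)c(OCc2ccccc2)c(CC=C(C)C)c1 | intermediate
6 | 1,2‑bis(benzyloxy)‑5‑ethynyl‑3‑(3‑methylbut‑2‑en‑1‑yl)benzene | C#Cc1cc(OCc2ccccc2)c(OCc2ccccc2)c(CC=C(C)C)c1 | intermediate
7 | {[3,4‑bis(benzyloxy)‑5‑(3‑methylbut‑2‑en‑1‑yl)phenyl]ethynyl}lithium (lithium acetylide, not isolated) | [Li]C#Cc1cc(OCc2ccccc2)c(OCc2ccccc2)c(CC=C(C)C)c1 | intermediate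
8 | lithium 2‑[3,4‑bis(benzyloxy)‑5‑(3‑methylbut‑2‑en‑1‑yl)phenyl]ethynolate (lithium ynolate, not isolated) | [Li+].[O-]C#Cc1cc(OCc2ccccc2)c(OCc2ccccc2)c(CC=C(C)C)c1 | intermediate
9 | ({[3,4‑bis(benzyloxy)‑5‑(3‑methylbut‑2‑en‑1‑yl)phenyl]ethynyl}oxy)tri(propan‑2‑yl)silane | CC(C)[Si](OC#Cc1cc(OCc2ccccc2)c(OCc2ccccc2)c(CC=C(C)C)c1)(C(C)C)C(C)C | intermediate
10 | [3,5‑bis(benzyloxy)phenyl](methylidene)oxonium triflate (aryloxymethyl oxocarbenium ion, not isolated) | C=[O+]c1cc(OCc2ccccc2)cc(OCc2ccccc2)c1.[O-]S(=O)(=O)C(F)(F)F | intermediate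
11 | {2‑[3,4‑bis(benzyloxy)‑5‑(3‑methylbut‑2‑en‑1‑yl)phenyl]‑3‑[3,5‑bis(benzyloxy)phenoxy]prop‑1‑en‑1‑ylidene}(triisopropylsilyl)oxonium triflate (O‑silyl ketenium ion, not isolated) | CC(C)[Si]([O+]=C=C(COc1cc(OCc2ccccc2)cc(OCc2ccccc2)c1)c1cc(OCc2ccccc2)c(OCc2ccccc2)c(CC=C(C)C)c1)(C(C)C)C(C)C.[O-]S(=O)(=O)C(F)(F)F | intermediate
12 | 5,7‑bis(benzyloxy)‑3‑[3,4‑bis(benzyloxy)‑5‑(3‑methylbut‑2‑en‑1‑yl)phenyl]‑4‑[(triisopropylsilyl)oxy]‑2H‑chromene | CC(C)[Si](OC1=C(c2cc(OCc3ccccc3)c(OCc3ccccc3)c(CC=C(C)C)c2)COc2cc(OCc3ccccc3)cc(OCc3ccccc3)c21)(C(C)C)C(C)C | intermediate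
13 | (3S)‑5,7‑bis(benzyloxy)‑3‑[3,4‑bis(benzyloxy)‑5‑(3‑methylbut‑2‑en‑1‑yl)phenyl]‑2,3‑dihydro‑4H‑chromen‑4‑one | CC(C)=CCc1cc([C@H]2COc3cc(OCc4ccccc4)cc(OCc4ccccc4)c3C2=O)cc(OCc2ccccc2)c1OCc1ccccc1 | intermediate
14 | (3S)‑5,7‑bis(benzyloxy)‑3‑[3,4‑bis(benzyloxy)‑5‑{[(2R)‑3,3‑dimethyloxiran‑2‑yl]methyl}phenyl]‑2,3‑dihydro‑4H‑chromen‑4‑one | CC1(C)O[C@@H]1Cc1cc([C@H]2COc3cc(OCc4ccccc4)cc(OCc4ccccc4)c3C2=O)cc(OCc2ccccc2)c1OCc1ccccc1 | intermediate
15 | (3S)‑3‑[3,4‑dihydroxy‑5‑{[(2R)‑3,3‑dimethyloxiran‑2‑yl]methyl}phenyl]‑5,7‑dihydroxy‑2,3‑dihydro‑4H‑chromen‑4‑one | CC1(C)O[C@@H]1Cc1cc([C@H]2COc3cc(O)cc(O)c3C2=O)cc(O)c1O | target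

**Step count and risks**

Total steps: 9. Longest linear sequence: 8 (steps 2 to 9, from 3).

Steps most likely to fail:

1. Step 6. The aryloxymethyl cation may be captured by ring A of a second molecule (oligomerisation), or the ynol ether may be lost by protonation before the C–C bond forms. The fallback builds ring C stepwise by known reactions, setting out from alkyne 6 and phenol 1 and returning at 12. The ynolate 8, made from 6 as in step 5, is quenched with HCl in MeOH instead of the silyl triflate (the end of a Kowalski homologation) to give methyl [3,4‑bis(benzyloxy)‑5‑(3‑methylbut‑2‑en‑1‑yl)phenyl]acetate F1. α‑Methylenation with paraformaldehyde, K2CO3 and Bu4NI in toluene gives methyl 2‑arylprop‑2‑enoate F2. Base‑catalysed oxa‑Michael addition of phenol 1 (cat. K2CO3, DMF) gives methyl 3‑[3,5‑bis(benzyloxy)phenoxy]‑2‑arylpropanoate F3. Me3SnOH in 1,2‑dichloroethane frees the 3‑aryloxy‑2‑arylpropanoic acid F4 without β‑elimination of the aryloxide. Intramolecular Friedel–Crafts acylation with (CF3CO)2O in CH2Cl2 at 0 °C closes ring C to the racemic ketone F5. i‑Pr3SiOTf and Et3N in CH2Cl2 then give silyl enol ether 12.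

2. Step 7. Facial selectivity of proton delivery may be poor with the bulky silyl group, or silyl transfer may be slow and let the protonation reverse. The fallback sets out from 12 and returns at 13. Bu4NF buffered with AcOH in THF at 0 °C removes the silyl group to give the racemic ketone F6 (the same structure as F5). Asymmetric transfer hydrogenation with dynamic kinetic resolution, RuCl(p‑cymene)[(S,S)‑TsDPEN] (divalent ruthenium) in HCO2H/Et3N, a reaction known on isoflavanones, gives the cis (3S,4S)‑isoflavan‑4‑ol F7. Dess–Martin periodinane with NaHCO3 in CH2Cl2 at 0 °C oxidises F7 back to the ketone 13 without touching C3.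

3. Step 9. The phenol next to the side chain may open the epoxide as it is unmasked (cyclisation to a dihydrobenzofuran or chromanol), or the epoxide may be reduced. The fallback changes the protecting group before the epoxide is made, setting out from 13 and returning at 15. BCl3 with pentamethylbenzene in CH2Cl2 at −78 °C removes the four benzyl groups in the presence of the alkene to give the prenylated tetraphenol F8. t‑BuMe2SiCl and imidazole in DMF silylate the three non‑chelated hydroxyls to give the tris(silyl) ether F9, the hydrogen‑bonded hydroxyl on C5 staying free. Shi epoxidation as in step 8 gives the epoxide F10. Bu4NF buffered with AcOH in THF at 0 °C then removes the silyl groups without hydrogen or a metal surface and gives 15.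

**Further compounds**

F1 | step 6 | methyl [3,4‑bis(benzyloxy)‑5‑(3‑methylbut‑2‑en‑1‑yl)phenyl]acetate | COC(=O)Cc1cc(OCc2ccccc2)c(OCc2ccccc2)c(CC=C(C)C)c1
F2 | step 6 | methyl 2‑[3,4‑bis(benzyloxy)‑5‑(3‑methylbut‑2‑en‑1‑yl)phenyl]prop‑2‑enoate | C=C(C(=O)OC)c1cc(OCc2ccccc2)c(OCc2ccccc2)c(CC=C(C)C)c1
F3 | step 6 | methyl 3‑[3,5‑bis(benzyloxy)phenoxy]‑2‑[3,4‑bis(benzyloxy)‑5‑(3‑methylbut‑2‑en‑1‑yl)phenyl]propanoate (racemic) | COC(=O)C(COc1cc(OCc2ccccc2)cc(OCc2ccccc2)c1)c1cc(OCc2ccccc2)c(OCc2ccccc2)c(CC=C(C)C)c1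
F4 | step 6 | 3‑[3,5‑bis(benzyloxy)phenoxy]‑2‑[3,4‑bis(benzyloxy)‑5‑(3‑methylbut‑2‑en‑1‑yl)phenyl]propanoic acid (racemic) | OC(=O)C(COc1cc(OCc2ccccc2)cc(OCc2ccccc2)c1)c1cc(OCc2ccccc2)c(OCc2ccccc2)c(CC=C(C)C)c1
F5 | step 6 | 5,7‑bis(benzyloxy)‑3‑[3,4‑bis(benzyloxy)‑5‑(3‑methylbut‑2‑en‑1‑yl)phenyl]‑2,3‑dihydro‑4H‑chromen‑4‑one (racemic) | CC(C)=CCc1cc(C2COc3cc(OCc4ccccc4)cc(OCc4ccccc4)c3C2=O)cc(OCc2ccccc2)c1OCc1ccccc1
F6 | step 7 | 5,7‑bis(benzyloxy)‑3‑[3,4‑bis(benzyloxy)‑5‑(3‑methylbut‑2‑en‑1‑yl)phenyl]‑2,3‑dihydro‑4H‑chromen‑4‑one (racemic) | CC(C)=CCc1cc(C2COc3cc(OCc4ccccc4)cc(OCc4ccccc4)c3C2=O)cc(OCc2ccccc2)c1OCc1ccccc1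
F7 | step 7 | (3S,4S)‑5,7‑bis(benzyloxy)‑3‑[3,4‑bis(benzyloxy)‑5‑(3‑methylbut‑2‑en‑1‑yl)phenyl]‑3,4‑dihydro‑2H‑chromen‑4‑ol | CC(C)=CCc1cc([C@H]2COc3cc(OCc4ccccc4)cc(OCc4ccccc4)c3[C@H]2O)cc(OCc2ccccc2)c1OCc1ccccc1
F8 | step 9 | (3S)‑3‑[3,4‑dihydroxy‑5‑(3‑methylbut‑2‑en‑1‑yl)phenyl]‑5,7‑dihydroxy‑2,3‑dihydro‑4H‑chromen‑4‑one | CC(C)=CCc1cc([C@H]2COc3cc(O)cc(O)c3C2=O)cc(O)c1O
F9 | step 9 | (3S)‑7‑[(tert‑butyldimethylsilyl)oxy]‑3‑[3,4‑bis{[tert‑butyldimethylsilyl]oxy}‑5‑(3‑methylbut‑2‑en‑1‑yl)phenyl]‑5‑hydroxy‑2,3‑dihydro‑4H‑chromen‑4‑one | CC(C)=CCc1cc([C@H]2COc3cc(O[Si](C)(C)C(C)(C)C)cc(O)c3C2=O)cc(O[Si](C)(C)C(C)(C)C)c1O[Si](C)(C)C(C)(C)C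
F10 | step 9 | (3S)‑7‑[(tert‑butyldimethylsilyl)oxy]‑3‑[3,4‑bis{[tert‑butyldimethylsilyl]oxy}‑5‑{[(2R)‑3,3‑dimethyloxiran‑2‑yl]methyl}phenyl]‑5‑hydroxy‑2,3‑dihydro‑4H‑chromen‑4‑one | CC1(C)O[C@@H]1Cc1cc([C@H]2COc3cc(O[Si](C)(C)C(C)(C)C)cc(O)c3C2=O)cc(O[Si](C)(C)C(C)(C)C)c1O[Si](C)(C)C(C)(C)C
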